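Monday's flask, charged with 6.7 mM of starting material, the limiting reagent at 2 equiv of second substrate, left a gap: at 120 s its target read 78.7%, so 1.43 mM of the charge did not stand as target.

common to all: free enzyme 0.0039 mol%
- Sunday's: starting material 10 mM; second substrate 2 equiv; the very flask that is asked about, followed so far
- Monday's: starting material 6.7 mM; second substrate 2 equiv; run made earlier
- flask: starting material 10 mM; second substrate 2.00 equiv; time 2.0 min

- Sunday's (time / s: target / %): 10.0: 63.4; 12.0: 73.3; 15.0: 82.1; 25.0: 89.1; 30.0: 87.1; 50.0: 83.5
- Monday's (time / s: target / %): 10.0: 56.3; 15.0: 73.7; 25.0: 87.6; 40.0: 83.2; 80.0: 77.9; 120: 78.7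

(readings scatter by 0.5 percentage points)

- a reading or a percentage of target counts all its forms, free or not

1. time up to 2.0 min at which target stands highest
2. the amount of target, in percent of the starting material charged, at that time

Sunday's flask read 83.5% at 50.0 s, which gave a shortfall, the amount of the charge in mM not standing as target, of 1.65 mM. The charge had grown 1.49 times from Monday's to Sunday's, but the shortfall had grown 1.15 times, less than the charge, though Sunday's reading stands at the earlier time, so I carried the shortfall in mM and not as a percentage.

Target in Sunday's flask stands highest when the shortfall stops falling, so I compared its rates of change on either side of the 25.0 s reading. Target gained 7 percentage points from 15.0 s to 25.0 s, then lost 2 points by 30.0 s. A straight line between these two mean rates, each placed at the middle of its interval, crosses zero at 0.413 min, so I committed to that time and to about 89.1%, the nearest reading.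

The forecast gave 90% (89% to 91.8%) at 0.35 min (0.3 min to 0.41 min), a time earlier than mine, and took the fall for “over-reaction or reversal that only takes over once the starting material is nearly gone”.

Sunday's flask gives its highest target, 89.4%, at 0.368 min, earlier than my reckoned time.

    starting material + free enzyme ⇌ first complex (K = 470 /M, k = 1.50 × 10⁶ /M/s)
    second complex → free enzyme + target (k = 5550 /s)
    target + free enzyme ⇌ isomer of the product + free enzyme, rate k3*[free enzyme]*[target] forward; the back reaction follows from the equilibrium constant (K = 0.280, k = 49100 /M/s)
    crystals ⇌ target, rate k4*(cs4 - [target]) while solid is left; crystals form when [target] > cs4 (solubility = 6.30 mM, k = 0.725 /s)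
    second substrate + loaded enzyme ⇌ second complex (K = 158 /M, k = 1.06 × 10⁷ /M/s)
    first complex ⇌ loaded enzyme + first product (K = 0.0580 M, k = 6070 /s)

At 2.00 min Sunday's flask held 0% starting material and 82.4% target, a shortfall of 1.76 mM against the 1.65 mM I had carried. The neighbour flask keeps the equivalents, the loading and the time of this recipe but starts from 25 mM of starting material. Carrying 1.65 mM over to that charge gives 93.4% target at the end. The neighbour flask ends with 92.9% target and 7.06% isomer of the product, a shortfall of 1.77 mM.

The runs are calculated with constants of no real substance; the scatter is artificial.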